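**Plan**

1. Retrosynthesis: the 4-methoxybenzyl (PMB) ether on O-9 is removed last. Before that, the seven-membered ring is opened at two bonds at once, C-6–C-7 and C-9–C-10, giving the trans-1,2-diformylcyclopentane 10 and the C3 reagent 15 (C-7, C-8 with its methylene, C-9).
2. Feature that allows this: C-6 and C-10 are both carbinol carbons sitting directly on the adjacent cyclopentane carbons C-5 and C-1. C-8 carries the exocyclic methylene between an allylic CH2 (C-7) and an oxygenated CH (C-9). The C-4 tertiary hydroxyl is cis to the formyl group on C-5 and so tells the two aldehydes apart.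
3. Forward: cyclopentane first (steps 1–4), reagent 15 (steps 5–7), then the seven-membered ring, the ester and three stereocentres in one chromium-mediated [4+3] annulation (step 8), then PMB removal (step 9).
4. Stereochemistry: C-1 from a ligand-controlled copper-catalysed conjugate addition; C-5 anti to the bulky alkenyl group on C-1; C-4 by addition anti to the C-5 substituent; C-6 by hydroxyl chelation; C-10 and C-9 from the bicyclic chair transition state of the ring closure.

Key step: step 8

Remark (numbering): daucane numbering is used in the text. C-1 is the methyl-bearing ring-fusion carbon, C-2/C-3 the ring CH2 groups, C-4 the C(OH)(i-Pr) carbon, C-5 the ring-fusion CH, C-6 the ester carbinol, C-7 the CH2, C-8 the C(=CH2), C-9 and C-10 the diol carbons (C-10 next to C-1).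
Remark (chemistry): the sense of induction of the chiral ligand in step 1 is not presumed; the ligand antipode that gives (R)-6 is used, both being available.

**Route**

Step 1
Reactants: 1 3-methylcyclopent-2-en-1-one; 2 1-bromo-2-methylprop-1-ene
Product: 6 (R)-trimethyl{[3-methyl-3-(2-methylprop-1-en-1-yl)cyclopent-1-en-1-yl]oxy}silane, via 2-methylprop-1-enyllithium 3 (not isolated), via dimethyl(2-methylprop-1-enyl)aluminium 4 (not isolated), via aluminium enolate 5 (not isolated)
Conditions: 2, t-BuLi (2 equiv), Et2O, −78 °C; Me2AlCl, −78 → −30 °C; 1, Cu(OTf)2 (5 mol %), N,N-bis[(R)-1-phenylethyl]-P,P-diphenylphosphinous amide (10 mol %), Et2O, −30 °C; then Me3SiOTf, Et3N, −30 → 0 °C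
Reagents that add atoms: trimethylsilyl trifluoromethanesulfonate, C[Si](C)(C)OS(=O)(=O)C(F)(F)F
Why: Copper-catalysed asymmetric conjugate addition of an alkenylalane to a β-methyl cyclic enone (alkenyl is transferred in preference to methyl) builds the quaternary C-1 with the ligand choosing the enone face, and O-silylation traps the enolate regiospecifically towards C-5.

Step 2
Reactants: 6 (R)-trimethyl{[3-methyl-3-(2-methylprop-1-en-1-yl)cyclopent-1-en-1-yl]oxy}silane
Product: 7 (2S,3R)-2-(dimethoxymethyl)-3-methyl-3-(2-methylprop-1-en-1-yl)cyclopentan-1-one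
Conditions: HC(OMe)3, Me3SiOTf (10 mol %), CH2Cl2, −78 °C
Reagents that add atoms: trimethyl orthoformate, COC(OC)OC
Why: Mukaiyama-type addition of the silyl enol ether to the dimethoxycarbenium ion puts the masked formyl carbon (future C-6) on C-5 only, and the electrophile should enter anti to the 2-methylprop-1-enyl group on C-1, whose cis methyl shields its face more than the ring methyl does, so that CH(OMe)2 ends cis to the C-1 methyl.

Step 3
Reactants: 7 (2S,3R)-2-(dimethoxymethyl)-3-methyl-3-(2-methylprop-1-en-1-yl)cyclopentan-1-one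
Product: 8 (1R,2R,3R)-2-(dimethoxymethyl)-3-methyl-3-(2-methylprop-1-en-1-yl)-1-(propan-2-yl)cyclopentan-1-ol
Conditions: i-PrMgCl, CeCl3, THF, −78 → 0 °C
Reagents that add atoms: isopropylmagnesium chloride, CC(C)[Mg]Cl
Why: Organocerium 1,2-addition suppresses enolisation of the hindered ketone, and the nucleophile should attack the C-4 carbonyl anti to the C-5 dimethoxymethyl group and the C-1 methyl, which lie on the same face, so the new hydroxyl is cis to both.

Step 4
Reactants: 8 (1R,2R,3R)-2-(dimethoxymethyl)-3-methyl-3-(2-methylprop-1-en-1-yl)-1-(propan-2-yl)cyclopentan-1-ol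
Product: 10 (1S,2R,3R)-3-hydroxy-1-methyl-3-(propan-2-yl)cyclopentane-1,2-dicarbaldehyde, via aldehyde acetal 9 (not isolated)
Conditions: O3, CH2Cl2, −78 °C; PPh3, −78 °C → rt; then 5% aq. oxalic acid, THF, 0 °C → rt; used crude
Reagents that add atoms: ozone, [O-][O+]=O; water, O
Why: Ozonolysis of the only C=C and mild acetal hydrolysis unveil both aldehydes without touching the stereocentres, and the epimerisable C-5 already holds its more stable configuration (formyl trans to isopropyl and to the other formyl group).

Step 5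
Reactants: 11 ethyl 2-(bromomethyl)prop-2-enoate
Product: 12 2-(bromomethyl)prop-2-en-1-ol
Conditions: i-Bu2AlH (2.2 equiv), CH2Cl2, −78 °C
Reagents that add atoms: none
Why: 1,2-Reduction of the unsaturated ester by the aluminium hydride at low temperature should give the allylic alcohol and leave the allylic bromide untouched.

Step 6
Reactants: 12 2-(bromomethyl)prop-2-en-1-ol
Product: 13 2-(bromomethyl)prop-2-enal
Conditions: MnO2, CH2Cl2, rt
Reagents that add atoms: none
Why: Oxidation of a primary allylic alcohol with activated MnO2 stops at the enal.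

Step 7
Reactants: 13 2-(bromomethyl)prop-2-enal; 14 (4-methoxyphenyl)methanol
Product: 15 3-bromo-2-{bis[(4-methoxybenzyl)oxy]methyl}prop-1-ene
Conditions: 14 (2.2 equiv), PPTS (cat.), 4 Å molecular sieves, CH2Cl2, rt
Reagents that add atoms: none
Why: Acid-catalysed acetalisation under dehydrating conditions is mild enough to spare the allylic bromide and the benzylic alcohol.

Step 8
Reactants: 10 (1S,2R,3R)-3-hydroxy-1-methyl-3-(propan-2-yl)cyclopentane-1,2-dicarbaldehyde; 15 3-bromo-2-{bis[(4-methoxybenzyl)oxy]methyl}prop-1-ene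
Product: 20 (3R,3aS,4S,7R,8S,8aS)-3,8-dihydroxy-7-[(4-methoxybenzyl)oxy]-8a-methyl-6-methylidene-3-(propan-2-yl)decahydroazulen-4-yl 3-methylbutanoate, via allylchromium reagent 16 (not isolated), via chromium alkoxide 17 (not isolated), via acetal ester 18 (not isolated), via alkoxyallylchromium 19 (not isolated)
Conditions: CrCl2 (6 equiv), THF (0.01 M), 0 °C, slow addition of 15 (1.05 equiv); 3-methylbutanoyl chloride (1.05 equiv), 0 °C; Me3SiI (1.2 equiv), −40 → 0 °C; aq. citric acid/MeOH work-up
Reagents that add atoms: 3-methylbutanoyl chloride, CC(C)CC(Cl)=O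
Why: Proposed new method: CrCl2 turns bromide 15 into allylchromium 16, which adds through its CH2 terminus in a chair transition state (Nozaki–Hiyama allylation) to the formyl group on C-5 of 10, the aldehyde held and activated by the cis tertiary hydroxyl (hydrogen bond or chromium chelate), and attack on the chelate face turned away from the quaternary C-1 should make C-6 S; the chromium alkoxide 17 is acylated at once by 3-methylbutanoyl chloride, which installs the ester while this is the only alkoxide in the flask and keeps that oxygen from capturing the cation of the next stage. Me3SiI then ionises the unsaturated acetal of 18 and two further equivalents of CrCl2 reduce the alkoxyallyl iodide to the γ-alkoxyallylchromium 19, which adds with allylic transposition through its oxygen-bearing carbon to the remaining neopentyl aldehyde, a 7-exo-trig carbonyl addition that closes the seven-membered carbocycle and leaves the exocyclic methylene. The closest known reactions are the intermolecular Nozaki–Hiyama allylation, the CrCl2/Me3SiI-mediated γ-alkoxyallylation of aldehydes with acrolein acetals and the [3+4] annulation of 1,4-dicarbonyl compounds with bifunctional allyl reagents; new is their union in one flask on one C3 reagent. Because the tether spans the chair transition state, the quaternary C-1 must sit axial on the aldehyde carbon with the C-1–C-5 bond over the six-membered array and the methyl group outside, so the C-10 oxygen should end anti to the angular methyl (S), and the 4-methoxybenzyloxy group should take the axial position anti to C-1 (Z-enol ether, reached by η1/η3 equilibration), which gives the cis relationship of O-9 and O-10 (C-9 R). The step needs site selectivity between two aldehydes, secured by the free C-4 hydroxyl, and the right orientation of the C3 unit, secured by the order of activation (bromide first, acetal only after Me3SiI); high dilution favours ring closure over oligomerisation.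

Step 9
Reactants: 20 (3R,3aS,4S,7R,8S,8aS)-3,8-dihydroxy-7-[(4-methoxybenzyl)oxy]-8a-methyl-6-methylidene-3-(propan-2-yl)decahydroazulen-4-yl 3-methylbutanoate
Product: 21 (3R,3aS,4S,7R,8S,8aS)-3,7,8-trihydroxy-8a-methyl-6-methylidene-3-(propan-2-yl)decahydroazulen-4-yl 3-methylbutanoate
Conditions: DDQ, CH2Cl2–pH 7 phosphate buffer (10:1), 0 °C
Reagents that add atoms: none
Why: Oxidative cleavage of the 4-methoxybenzyl ether by DDQ (benzylic hydride abstraction, then hydrolysis of the oxocarbenium ion) should free the C-9 hydroxyl under neutral conditions that spare the ester, the exocyclic alkene and the tertiary alcohol.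

**Compound list**

1 | 3-methylcyclopent-2-en-1-one | CC1=CC(=O)CC1 | starting material
2 | 1-bromo-2-methylprop-1-ene | CC(C)=CBr | starting material
3 | (2-methylprop-1-en-1-yl)lithium | [Li]C=C(C)C | intermediate
4 | dimethyl(2-methylprop-1-en-1-yl)aluminium | C[Al](C)C=C(C)C | intermediate
5 | dimethylaluminium (R)-3-methyl-3-(2-methylprop-1-en-1-yl)cyclopent-1-en-1-olate | C[Al](C)OC1=C[C@](C)(CC1)C=C(C)C | intermediate
6 | (R)-trimethyl{[3-methyl-3-(2-methylprop-1-en-1-yl)cyclopent-1-en-1-yl]oxy}silane | C[Si](C)(C)OC1=C[C@](C)(CC1)C=C(C)C | intermediate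
7 | (2S,3R)-2-(dimethoxymethyl)-3-methyl-3-(2-methylprop-1-en-1-yl)cyclopentan-1-one | COC(OC)[C@@H]1[C@](C)(CCC1=O)C=C(C)C | intermediate
8 | (1R,2R,3R)-2-(dimethoxymethyl)-3-methyl-3-(2-methylprop-1-en-1-yl)-1-(propan-2-yl)cyclopentan-1-ol | COC(OC)[C@@H]1[C@](C)(CC[C@@]1(O)C(C)C)C=C(C)C | intermediate
9 | (1S,2R,3R)-2-(dimethoxymethyl)-3-hydroxy-1-methyl-3-(propan-2-yl)cyclopentane-1-carbaldehyde | COC(OC)[C@@H]1[C@](C)(CC[C@@]1(O)C(C)C)C=O | intermediate
10 | (1S,2R,3R)-3-hydroxy-1-methyl-3-(propan-2-yl)cyclopentane-1,2-dicarbaldehyde | O=C[C@@H]1[C@](C)(CC[C@@]1(O)C(C)C)C=O | intermediate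
11 | ethyl 2-(bromomethyl)prop-2-enoate | C=C(CBr)C(=O)OCC | starting material
12 | 2-(bromomethyl)prop-2-en-1-ol | C=C(CBr)CO | intermediate
13 | 2-(bromomethyl)prop-2-enal | C=C(CBr)C=O | intermediate
14 | (4-methoxyphenyl)methanol | COc1ccc(CO)cc1 | starting material
15 | 3-bromo-2-{bis[(4-methoxybenzyl)oxy]methyl}prop-1-ene | C=C(CBr)C(OCc1ccc(OC)cc1)OCc1ccc(OC)cc1 | intermediate
16 | {2-[bis((4-methoxybenzyl)oxy)methyl]prop-2-en-1-yl}chromium dichloride | C=C(C[Cr](Cl)Cl)C(OCc1ccc(OC)cc1)OCc1ccc(OC)cc1 | intermediate
17 | dichlorochromium alkoxide of (1S,2S,3R)-2-[(1S)-3-{bis[(4-methoxybenzyl)oxy]methyl}-1-hydroxybut-3-en-1-yl]-3-hydroxy-1-methyl-3-(propan-2-yl)cyclopentane-1-carbaldehyde | C=C(C[C@H](O[Cr](Cl)Cl)[C@@H]1[C@](C)(CC[C@@]1(O)C(C)C)C=O)C(OCc1ccc(OC)cc1)OCc1ccc(OC)cc1 | intermediate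
18 | (1S)-3-{bis[(4-methoxybenzyl)oxy]methyl}-1-[(1S,2S,5R)-2-formyl-5-hydroxy-2-methyl-5-(propan-2-yl)cyclopentyl]but-3-en-1-yl 3-methylbutanoate | C=C(C[C@H](OC(=O)CC(C)C)[C@@H]1[C@](C)(CC[C@@]1(O)C(C)C)C=O)C(OCc1ccc(OC)cc1)OCc1ccc(OC)cc1 | intermediate
19 | (Z)-γ-alkoxyallylchromium dichloride from 18: Cl2Cr–CH2–C(=CH–O-4-methoxybenzyl)–CH2–CH(O-3-methylbutanoyl)–cyclopentyl, stereocentres as in 18 | Cl[Cr](Cl)C/C(C[C@H](OC(=O)CC(C)C)[C@@H]1[C@](C)(CC[C@@]1(O)C(C)C)C=O)=C\OCc1ccc(OC)cc1 | intermediate
20 | (3R,3aS,4S,7R,8S,8aS)-3,8-dihydroxy-7-[(4-methoxybenzyl)oxy]-8a-methyl-6-methylidene-3-(propan-2-yl)decahydroazulen-4-yl 3-methylbutanoate | C=C1C[C@H](OC(=O)CC(C)C)[C@@H]2[C@](C)(CC[C@@]2(O)C(C)C)[C@H](O)[C@@H]1OCc1ccc(OC)cc1 | intermediate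
21 | (3R,3aS,4S,7R,8S,8aS)-3,7,8-trihydroxy-8a-methyl-6-methylidene-3-(propan-2-yl)decahydroazulen-4-yl 3-methylbutanoate | C=C1C[C@H](OC(=O)CC(C)C)[C@@H]2[C@](C)(CC[C@@]2(O)C(C)C)[C@H](O)[C@@H]1O | target

**Step count and risks**

Total steps: 9. Longest linear sequence: 6 (steps 1, 2, 3, 4, 8, 9).

Steps most likely to fail:

1. Step 8 (Proposed new method). What may go wrong: loss of site selectivity between the two formyl groups in the first addition, capture or premature reduction of the oxocarbenium ion in the second stage, or oligomerisation instead of ring closure. The fallback makes the two bonds in separate, known operations and closes the ring by a different event. It sets out from 10 (and 15). Indium-mediated Barbier allylation in THF–water, where chelation by the free hydroxyl should direct the addition, gives the homoallylic alcohol F1. Acylation with 3-methylbutanoic anhydride and DMAP gives ester 18, now isolated. PPTS in aqueous acetone hydrolyses the acetal to the enal F2. A chromium-mediated pinacol-type cross-coupling of the enal with the remaining aldehyde (CrCl2, Et3SiCl, THF, high dilution; then Bu4NF/AcOH) should close the seven-membered ring as the cis-diol, and the route is rejoined at 21.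

2. Step 2. What may go wrong: poor facial selectivity of the orthoformate addition, because methyl and 2-methylprop-1-enyl on C-1 may not differ enough in size; the wrong C-5 epimer would also misdirect step 3. The fallback builds the quaternary carbon with a much larger alkenyl group and unmasks it differently. It sets out from 1. Ethynyltrimethylsilane and i-Bu2AlH give the vinylalane F3. Its copper-catalysed asymmetric conjugate addition to 1 (Cu(OTf)2, chiral N-heterocyclic carbene ligand) gives the aluminium enolate F4, which Me3SiOTf converts into the silyl enol ether F5. The same orthoformate addition, now past a face blocked by the 1-silylvinyl group, should give the keto acetal F6, and i-PrMgCl/CeCl3 the tertiary alcohol F7. Lemieux–Johnson cleavage (OsO4 cat., NaIO4, 2,6-lutidine) gives the acylsilane F8. Bu4NF in wet THF (Brook rearrangement and protonation) converts it into the aldehyde, and the route is rejoined at 9.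

3. Step 1. What may go wrong: slow alkenyl transfer to the five-membered enone or low enantioselectivity. The fallback reverses the order in which the two substituents reach the quaternary carbon. It sets out from 2. Magnesium in THF gives the Grignard reagent F9. Addition to 3-ethoxycyclopent-2-en-1-one followed by aqueous acid (Stork–Danheiser transposition) gives the dienone F10. Copper-catalysed 1,4-selective asymmetric conjugate addition of MeMgBr (Cu(OTf)2, chiral N-heterocyclic carbene ligand, Et2O, −30 °C) gives the magnesium enolate F11. Me3SiCl/Et3N silylates it, and the route is rejoined at 6.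

Further compounds
F1 | step 8 | (1S,2S,3R)-2-[(1S)-3-{bis[(4-methoxybenzyl)oxy]methyl}-1-hydroxybut-3-en-1-yl]-3-hydroxy-1-methyl-3-(propan-2-yl)cyclopentane-1-carbaldehyde | C=C(C[C@H](O)[C@@H]1[C@](C)(CC[C@@]1(O)C(C)C)C=O)C(OCc1ccc(OC)cc1)OCc1ccc(OC)cc1
F2 | step 8 | (1S)-3-formyl-1-[(1S,2S,5R)-2-formyl-5-hydroxy-2-methyl-5-(propan-2-yl)cyclopentyl]but-3-en-1-yl 3-methylbutanoate | C=C(C[C@H](OC(=O)CC(C)C)[C@@H]1[C@](C)(CC[C@@]1(O)C(C)C)C=O)C=O
F3 | step 2 | [1-(trimethylsilyl)ethenyl]bis(2-methylpropyl)aluminium | C=C([Si](C)(C)C)[Al](CC(C)C)CC(C)C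
F4 | step 2 | bis(2-methylpropyl)aluminium (S)-3-methyl-3-[1-(trimethylsilyl)ethenyl]cyclopent-1-en-1-olate | CC(C)C[Al](CC(C)C)OC1=C[C@](C)(CC1)C(=C)[Si](C)(C)C
F5 | step 2 | (S)-trimethyl({3-methyl-3-[1-(trimethylsilyl)ethenyl]cyclopent-1-en-1-yl}oxy)silane | C[Si](C)(C)OC1=C[C@](C)(CC1)C(=C)[Si](C)(C)C
F6 | step 2 | (2S,3S)-2-(dimethoxymethyl)-3-methyl-3-[1-(trimethylsilyl)ethenyl]cyclopentan-1-one | COC(OC)[C@@H]1[C@](C)(CCC1=O)C(=C)[Si](C)(C)C
F7 | step 2 | (1R,2R,3S)-2-(dimethoxymethyl)-3-methyl-1-(propan-2-yl)-3-[1-(trimethylsilyl)ethenyl]cyclopentan-1-ol | COC(OC)[C@@H]1[C@](C)(CC[C@@]1(O)C(C)C)C(=C)[Si](C)(C)C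
F8 | step 2 | [(1S,2R,3R)-2-(dimethoxymethyl)-3-hydroxy-1-methyl-3-(propan-2-yl)cyclopentyl](trimethylsilyl)methanone | COC(OC)[C@@H]1[C@](C)(CC[C@@]1(O)C(C)C)C(=O)[Si](C)(C)C
F9 | step 1 | (2-methylprop-1-en-1-yl)magnesium bromide | CC(C)=C[Mg]Br
F10 | step 1 | 3-(2-methylprop-1-en-1-yl)cyclopent-2-en-1-one | CC(C)=CC1=CC(=O)CC1
F11 | step 1 | bromomagnesium (R)-3-methyl-3-(2-methylprop-1-en-1-yl)cyclopent-1-en-1-olate | Br[Mg]OC1=C[C@](C)(CC1)C=C(C)C
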